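**Retrosynthetic overview**
1. The target is methyl 8β-acetoxy-3α-angeloyloxy-5α-hydroperoxyeudesma-4(15),11(13)-dien-12-oate (3R,5S,7R,8R,10R). The C5–OOH / C4=C15 unit goes back to a C4=C5 alkene (singlet-oxygen ene reaction, last step), the 3α-ester to a 4-en-3-one, and the enone to a C3=C4 alkene (α-epoxide, 4β-bromo-3-ketone, dehydrobromination).
2. The C7 acrylate and C8 acetate go back to a C8 ketone: C7 alkylation, hydride reduction to the cis 12,8β-lactone, Mannich base, ring opening with elimination, acetylation.
3. Key disconnection: bonds C4–C5 and C9–C10 of the trans-decalin are cut together. In the forward direction one gold-catalysed enantioselective cascade on an acyclic (E)-enyne silyl enol ether closes ring A first and ring B second.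
4. Structural feature used: the methyl-bearing carbons C4 and C10 flank C5 in a 1,3 (head-to-tail isoprenoid) array in ring A, and ring B carries its oxygen at C8, where an enol ether terminator leaves a ketone.
5. The chain is built from a bromo ketal Grignard reagent, methacrolein and triethyl orthoacetate (Johnson–Claisen for the E alkene), then Corey–Fuchs homologation to the methyl alkyne.

Key step: step 8

Numbering: eudesmane numbering is used for all bicyclic compounds (ring A = C1–C5 and C10; ring B = C5–C10; C14 = methyl on C10; C15 = carbon on C4; C11–C13 = side chain on C7); α is the face opposite the C10 methyl group.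
Assumption: the ligand in step 8 is taken as whichever antipode gives the (5R,10R) enantiomer of the cyclisation product (5α-H, 10β-methyl).
Remark: the bromo ketal starting material is the commercial ethylene ketal of 4-bromobutan-2-one.

Step 1
Reactants: 1 2-(2-bromoethyl)-2-methyl-1,3-dioxolane; 2 methacrolein
Product: 4 (±)-2-methyl-5-(2-methyl-1,3-dioxolan-2-yl)pent-1-en-3-ol, via Grignard reagent 3 (not isolated)
Conditions: Mg, THF, 30 °C; then 2, −78 → 0 °C; aqueous work-up
Reagents that add atoms: none
Why: Grignard 1,2-addition to the enal carbonyl is fast at low temperature, the ketal is inert, and the new carbinol centre is left racemic because step 2 destroys it.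

Step 2
Reactants: 4 (±)-2-methyl-5-(2-methyl-1,3-dioxolan-2-yl)pent-1-en-3-ol; 5 triethyl orthoacetate
Product: 7 ethyl (4E)-4-methyl-7-(2-methyl-1,3-dioxolan-2-yl)hept-4-enoate, via mixed ketene acetal 6 (not isolated)
Conditions: 5 (5 equiv), EtCO2H (cat.), 140 °C, EtOH distilled off
Reagents that add atoms: none
Why: Johnson–Claisen rearrangement through a chair transition state with the carbinol substituent equatorial should give the E trisubstituted C5=C10 alkene and attach the two-carbon ester arm (C2, C3) to C1.

Step 3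
Reactants: 7 ethyl (4E)-4-methyl-7-(2-methyl-1,3-dioxolan-2-yl)hept-4-enoate
Product: 8 (4E)-4-methyl-7-(2-methyl-1,3-dioxolan-2-yl)hept-4-enal
Conditions: i-Bu2AlH (1.05 equiv), CH2Cl2, −78 °C; aq. potassium sodium tartrate
Reagents that add atoms: none
Why: Partial ester reduction by i-Bu2AlH at −78 °C stops at the tetrahedral aluminium hemiacetal, which releases the aldehyde on work-up.

Step 4
Reactants: 8 (4E)-4-methyl-7-(2-methyl-1,3-dioxolan-2-yl)hept-4-enal
Product: 9 2-[(3E)-8,8-dibromo-4-methylocta-3,7-dien-1-yl]-2-methyl-1,3-dioxolane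
Conditions: CBr4, PPh3, Zn, CH2Cl2, 23 °C (ylide preformed); then 8, 23 °C
Reagents that add atoms: carbon tetrabromide, BrC(Br)(Br)Br
Why: Corey–Fuchs dibromo-olefination (Wittig type) of an unhindered aldehyde, run in the zinc variant so that the medium stays neutral and the ketal survives.

Step 5
Reactants: 9 2-[(3E)-8,8-dibromo-4-methylocta-3,7-dien-1-yl]-2-methyl-1,3-dioxolane
Product: 11 2-methyl-2-[(3E)-4-methylnon-3-en-7-yn-1-yl]-1,3-dioxolane, via lithium acetylide 10 (not isolated)
Conditions: n-BuLi (2.1 equiv), THF, −78 → 0 °C; then MeI, −78 → 23 °C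
Reagents that add atoms: iodomethane, CI
Why: Second stage of the Corey–Fuchs sequence (bromine–lithium exchange, 1,2-shift to the alkyne, deprotonation) followed by C-methylation of the acetylide gives the internal methyl alkyne C15–C4≡C3.

Step 6
Reactants: 11 2-methyl-2-[(3E)-4-methylnon-3-en-7-yn-1-yl]-1,3-dioxolane
Product: 12 (5E)-6-methylundec-5-en-9-yn-2-one
Conditions: 1 M aq. HCl, THF, 23 °C
Reagents that add atoms: water, O
Why: Acid-catalysed ketal hydrolysis frees the methyl ketone and leaves the alkene and the internal alkyne untouched.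

Step 7
Reactants: 12 (5E)-6-methylundec-5-en-9-yn-2-one
Product: 14 tert-butyl(dimethyl){[(5E)-6-methylundeca-1,5-dien-9-yn-2-yl]oxy}silane, via lithium enolate 13 (not isolated)
Conditions: LDA (1.1 equiv), THF, −78 °C; then TBSCl, DMPU, −78 → 0 °C
Reagents that add atoms: tert-butyldimethylsilyl chloride, CC(C)(C)[Si](C)(C)Cl
Why: Kinetic deprotonation of a methyl ketone by LDA removes the less hindered methyl proton and O-silylation fixes the terminal enol ether C8=C9.

Step 8
Reactants: 14 tert-butyl(dimethyl){[(5E)-6-methylundeca-1,5-dien-9-yn-2-yl]oxy}silane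
Product: 15 (4aR,8aR)-5,8a-dimethyl-3,4,4a,7,8,8a-hexahydronaphthalen-2(1H)-one (11,12,13-trinoreudesm-3-en-8-one)
Conditions: DTBM-MeO-BIPHEP(AuCl)2 (3 mol %; ligand antipode chosen for the 4aR,8aR ketone), AgSbF6 (3 mol %), i-PrOH (1.2 equiv), toluene, −20 → 23 °C
Reagents that add atoms: none
Why: Proposed new method: the cationic monovalent gold complex binds the C3≡C4 alkyne, the alkene carbon C5 adds to C4 anti to the metal and closes ring A in 6-endo-dig mode (C3 becomes an alkenylgold carbon), and the tertiary cation at C10 is captured by C9 of the enol ether, which closes ring B in 6-endo-trig mode, while 2-propanol takes the silyl group from the oxocarbenium ion and supplies the proton that cleaves the C3–Au bond. The closest known reaction type is the gold-catalysed enantioselective alkyne-initiated polyene cyclisation of enynes with digold bisphosphine chlorides and heteroatom or arene terminators, together with the gold-catalysed 6-endo double cyclisation of 1,5-enynes that carry a substituent on the inner alkene carbon; an internal methyl alkyne combined with a silyl enol ether carbon terminator has not been shown. C5 is set by the chiral ligand, which selects the alkene face that attacks the gold-bound alkyne. C10 follows from C5, because C4 and C9 add anti across the E alkene in a chair–chair fold, which gives the trans ring fusion. The step needs 6-endo instead of 5-endo (cyclopropyl carbene) closure and ring closure instead of proton loss: the methyl group on C10 makes the 6-endo cation tertiary, and the enol ether carbon C9 lies in reach for a chair six-membered transition state.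

Step 9
Reactants: 15 11,12,13-trinoreudesm-3-en-8-one
Product: 18 methyl 8-oxo-13-noreudesm-3-en-12-oate (7α-H), via lithium enolate 16 (not isolated), via 7-epimeric keto ester 17 (not isolated)
Conditions: LDA (1.05 equiv), THF, −78 °C; BrCH2CO2Me, DMPU, −78 → −30 °C; then K2CO3 (0.2 equiv), MeOH, 23 °C
Reagents that add atoms: methyl bromoacetate, BrCC(=O)OC
Why: Kinetic enolisation should occur at C7 (C9 is shielded by the quaternary C10), and enolate alkylation is followed by base equilibration through the enol, which places the C7 side chain in the equatorial β position.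

Step 10
Reactants: 18 methyl 8-oxo-13-noreudesm-3-en-12-oate
Product: 20 13-noreudesm-3-en-12,8β-olide (cis-fused γ-lactone), via lithium alkoxide 19 (not isolated)
Conditions: LiBH(s-Bu)3 (1.1 equiv), THF, −78 → 23 °C; H2O
Reagents that add atoms: none
Why: The bulky borohydride attacks the C8 ketone along the equatorial α trajectory, away from the axial C10 methyl group, to give the axial 8β-alkoxide, which closes onto the cis ester arm (lactonisation).

Step 11
Reactants: 20 13-noreudesm-3-en-12,8β-olide
Product: 22 13-(dimethylamino)eudesm-3-en-12,8β-olide (C11 epimers), via lithium enolate 21 (not isolated)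
Conditions: LDA (1.2 equiv), THF, −78 °C; then CH2=NMe2+ I−, −78 → 23 °C
Reagents that add atoms: dimethylmethyleneammonium iodide, C=[N+](C)C.[I-]
Why: Mannich aminomethylation of the lactone enolate with the preformed iminium salt installs C13, and the configuration at C11 is immaterial because C11 becomes trigonal in step 12.

Step 12
Reactants: 22 13-(dimethylamino)eudesm-3-en-12,8β-olide
Product: 25 methyl 8β-hydroxyeudesma-3,11(13)-dien-12-oate, via potassium carboxylate 23 (not isolated), via ammonium ester 24 (not isolated)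
Conditions: KOH (1.05 equiv), H2O/1,4-dioxane, 23 °C; evaporate; then MeI (5 equiv), K2CO3 (2 equiv), DMF, 0 → 23 °C
Reagents that add atoms: potassium hydroxide, [K+].[OH-]; iodomethane, CI
Why: Saponification opens the lactone while no Michael acceptor is present, MeI then alkylates the carboxylate and quaternises the amine, and the β-ammonium ester undergoes E1cB (Hofmann-type) elimination to the acrylate.

Step 13
Reactants: 25 methyl 8β-hydroxyeudesma-3,11(13)-dien-12-oate
Product: 26 methyl 8β-acetoxyeudesma-3,11(13)-dien-12-oate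
Conditions: Ac2O, Et3N, DMAP (cat.), CH2Cl2, 0 → 23 °C (25 used at once)
Reagents that add atoms: acetic anhydride, CC(=O)OC(C)=O
Why: DMAP-catalysed acylation of the axial 8β-hydroxyl should outrun its return to the lactone and closes that pathway for the rest of the route.

Step 14
Reactants: 26 methyl 8β-acetoxyeudesma-3,11(13)-dien-12-oate
Product: 27 methyl 8β-acetoxy-3α,4α-epoxyeudesm-11(13)-en-12-oate
Conditions: mCPBA, NaHCO3, CH2Cl2, 0 °C
Reagents that add atoms: 3-chloroperoxybenzoic acid, OOC(=O)c1cccc(Cl)c1
Why: Prilezhaev epoxidation takes the electron-rich trisubstituted C3=C4 alkene (the acrylate is electron-poor) from the α face, opposite the axial C10 methyl group, which sets C3 and C4.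

Step 15
Reactants: 27 methyl 8β-acetoxy-3α,4α-epoxyeudesm-11(13)-en-12-oate
Product: 28 methyl 8β-acetoxy-4β-bromo-3α-hydroxyeudesm-11(13)-en-12-oate
Conditions: 48% aq. HBr, CHCl3, 0 °C
Reagents that add atoms: hydrogen bromide, Br
Why: Acid-mediated epoxide opening follows the Fürst–Plattner rule and the preference for the tertiary carbon, so bromide enters at C4 from the β face with inversion and the 3α C–O bond is kept (trans-diaxial bromohydrin).

Step 16
Reactants: 28 methyl 8β-acetoxy-4β-bromo-3α-hydroxyeudesm-11(13)-en-12-oate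
Product: 29 methyl 8β-acetoxy-4β-bromo-3-oxoeudesm-11(13)-en-12-oate
Conditions: Dess–Martin periodinane, CH2Cl2, 23 °C
Reagents that add atoms: none
Why: Dess–Martin oxidation of the secondary alcohol proceeds without base, which avoids return of the trans-diaxial bromohydrin to the epoxide.

Step 17
Reactants: 29 methyl 8β-acetoxy-4β-bromo-3-oxoeudesm-11(13)-en-12-oate
Product: 30 methyl 8β-acetoxy-3-oxoeudesma-4,11(13)-dien-12-oate
Conditions: Li2CO3, LiBr, DMF, 100 °C
Reagents that add atoms: none
Why: E2 dehydrobromination of the tertiary α-bromo ketone, in which the axial 4β-bromide is antiperiplanar to the axial 5α-hydrogen, should give the conjugated tetrasubstituted C4=C5 enone, so the position of the double bond is fixed by where the bromide was placed.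

Step 18
Reactants: 30 methyl 8β-acetoxy-3-oxoeudesma-4,11(13)-dien-12-oate
Product: 31 methyl 8β-acetoxy-3α-hydroxyeudesma-4,11(13)-dien-12-oate
Conditions: (S)-2-methyl-CBS-oxazaborolidine (0.5 equiv), catecholborane (1.5 equiv), toluene, −78 °C
Reagents that add atoms: none
Why: Corey–Bakshi–Shibata reduction is a reagent-controlled 1,2-reduction in which the 4-methyl-substituted alkene arm acts as the large group, so the (S)-catalyst should deliver hydride to the β face and set 3α-OH (3R), while catecholborane leaves the acrylate and the acetate alone.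

Step 19
Reactants: 31 methyl 8β-acetoxy-3α-hydroxyeudesma-4,11(13)-dien-12-oate; 32 angelic acid
Product: 34 methyl 8β-acetoxy-3α-(angeloyloxy)eudesma-4,11(13)-dien-12-oate, via mixed anhydride 33 (not isolated)
Conditions: 32, 2,4,6-trichlorobenzoyl chloride, Et3N, toluene, 23 °C; then 31, 80 °C
Reagents that add atoms: none
Why: Yamaguchi-type esterification through the hindered mixed anhydride acylates the allylic alcohol with retention at C3 and, run without a nucleophilic amine catalyst, should keep the Z geometry of the angelate.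

Step 20
Reactants: 34 methyl 8β-acetoxy-3α-(angeloyloxy)eudesma-4,11(13)-dien-12-oate
Product: 35 methyl 8β-acetoxy-3α-(angeloyloxy)-5α-hydroperoxyeudesma-4(15),11(13)-dien-12-oate (CNP0116769.2)
Conditions: O2, tetraphenylporphyrin (cat.), visible light, CH2Cl2, −20 °C
Reagents that add atoms: dioxygen, O=O
Why: Schenck ene reaction of singlet oxygen with the only electron-rich (tetrasubstituted) alkene should occur on the α face opposite the C10 methyl group, where the only allylic hydrogens that can align with the π system are those of the C4 methyl group (H-3 is β and H-6α lies near the alkene plane), so oxygen bonds to C5 (5α-OOH, 5S) and the double bond moves to C4=C15.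

**Compound list**
1 | 2-(2-bromoethyl)-2-methyl-1,3-dioxolane | CC1(CCBr)OCCO1 | starting material
2 | methacrolein (2-methylprop-2-enal) | CC(=C)C=O | starting material
3 | [2-(2-methyl-1,3-dioxolan-2-yl)ethyl]magnesium bromide | CC1(CC[Mg]Br)OCCO1 | intermediate
4 | (±)-2-methyl-5-(2-methyl-1,3-dioxolan-2-yl)pent-1-en-3-ol | CC(=C)C(O)CCC1(C)OCCO1 | intermediate
5 | triethyl orthoacetate | CCOC(C)(OCC)OCC | starting material
6 | mixed ketene acetal, 2-{3-[(1-ethoxyethenyl)oxy]-4-methylpent-4-en-1-yl}-2-methyl-1,3-dioxolane | C=C(OCC)OC(CCC1(C)OCCO1)C(C)=C | intermediate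
7 | ethyl (4E)-4-methyl-7-(2-methyl-1,3-dioxolan-2-yl)hept-4-enoate | CCOC(=O)CC/C(C)=C/CCC1(C)OCCO1 | intermediate
8 | (4E)-4-methyl-7-(2-methyl-1,3-dioxolan-2-yl)hept-4-enal | O=CCC/C(C)=C/CCC1(C)OCCO1 | intermediate
9 | 2-[(3E)-8,8-dibromo-4-methylocta-3,7-dien-1-yl]-2-methyl-1,3-dioxolane | BrC(Br)=CCC/C(C)=C/CCC1(C)OCCO1 | intermediate
10 | lithium acetylide of 2-methyl-2-[(3E)-4-methyloct-3-en-7-yn-1-yl]-1,3-dioxolane | [Li]C#CCC/C(C)=C/CCC1(C)OCCO1 | intermediate
11 | 2-methyl-2-[(3E)-4-methylnon-3-en-7-yn-1-yl]-1,3-dioxolane | CC#CCC/C(C)=C/CCC1(C)OCCO1 | intermediate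
12 | (5E)-6-methylundec-5-en-9-yn-2-one | CC(=O)CC/C=C(\C)CCC#CC | intermediate
13 | lithium (5E)-6-methylundeca-1,5-dien-9-yn-2-olate | [Li]OC(=C)CC/C=C(\C)CCC#CC | intermediate
14 | tert-butyl(dimethyl){[(5E)-6-methylundeca-1,5-dien-9-yn-2-yl]oxy}silane | C=C(O[Si](C)(C)C(C)(C)C)CC/C=C(\C)CCC#CC | intermediate
15 | (4aR,8aR)-5,8a-dimethyl-3,4,4a,7,8,8a-hexahydronaphthalen-2(1H)-one (11,12,13-trinoreudesm-3-en-8-one; 5α-H, 10β-methyl) | C1C[C@H]2C(C)=CCC[C@]2(C)CC1=O | intermediate
16 | lithium C7–C8 enolate of 15 | [Li]OC1=CC[C@H]2C(C)=CCC[C@]2(C)C1 | intermediate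
17 | methyl 8-oxo-13-noreudesm-3-en-12-oate, 7β-H epimer (side chain α, axial) | COC(=O)C[C@@H]1C[C@H]2C(C)=CCC[C@]2(C)CC1=O | intermediate
18 | methyl 8-oxo-13-noreudesm-3-en-12-oate (7α-H; side chain β, equatorial) | COC(=O)C[C@H]1C[C@H]2C(C)=CCC[C@]2(C)CC1=O | intermediate
19 | lithium alkoxide of methyl 8β-hydroxy-13-noreudesm-3-en-12-oate | COC(=O)C[C@H]1C[C@H]2C(C)=CCC[C@]2(C)C[C@H]1O[Li] | intermediate
20 | 13-noreudesm-3-en-12,8β-olide (7α-H, 8α-H, cis-fused) | O=C1C[C@H]2C[C@H]3C(C)=CCC[C@]3(C)C[C@H]2O1 | intermediate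
21 | lithium enolate of lactone 20 | [Li]OC1=C[C@H]2C[C@H]3C(C)=CCC[C@]3(C)C[C@H]2O1 | intermediate
22 | 13-(dimethylamino)eudesm-3-en-12,8β-olide (C11 epimers) | O=C1C(CN(C)C)[C@H]2C[C@H]3C(C)=CCC[C@]3(C)C[C@H]2O1 | intermediate
23 | potassium 13-(dimethylamino)-8β-hydroxyeudesm-3-en-12-oate | CN(C)CC(C(=O)[O-])[C@H]1C[C@H]2C(C)=CCC[C@]2(C)C[C@H]1O.[K+] | intermediate
24 | methyl 8β-hydroxy-13-(trimethylammonio)eudesm-3-en-12-oate iodide | C[N+](C)(C)CC(C(=O)OC)[C@H]1C[C@H]2C(C)=CCC[C@]2(C)C[C@H]1O.[I-] | intermediate
25 | methyl 8β-hydroxyeudesma-3,11(13)-dien-12-oate | C=C(C(=O)OC)[C@H]1C[C@H]2C(C)=CCC[C@]2(C)C[C@H]1O | intermediate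
26 | methyl 8β-acetoxyeudesma-3,11(13)-dien-12-oate | C=C(C(=O)OC)[C@H]1C[C@H]2C(C)=CCC[C@]2(C)C[C@H]1OC(C)=O | intermediate
27 | methyl 8β-acetoxy-3α,4α-epoxyeudesm-11(13)-en-12-oate | C=C(C(=O)OC)[C@H]1C[C@H]2[C@]3(C)O[C@@H]3CC[C@]2(C)C[C@H]1OC(C)=O | intermediate
28 | methyl 8β-acetoxy-4β-bromo-3α-hydroxyeudesm-11(13)-en-12-oate (4α-methyl) | C=C(C(=O)OC)[C@H]1C[C@H]2[C@@](C)(Br)[C@H](O)CC[C@]2(C)C[C@H]1OC(C)=O | intermediate
29 | methyl 8β-acetoxy-4β-bromo-3-oxoeudesm-11(13)-en-12-oate | C=C(C(=O)OC)[C@H]1C[C@H]2[C@@](C)(Br)C(=O)CC[C@]2(C)C[C@H]1OC(C)=O | intermediate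
30 | methyl 8β-acetoxy-3-oxoeudesma-4,11(13)-dien-12-oate | C=C(C(=O)OC)[C@H]1CC2=C(C)C(=O)CC[C@]2(C)C[C@H]1OC(C)=O | intermediate
31 | methyl 8β-acetoxy-3α-hydroxyeudesma-4,11(13)-dien-12-oate | C=C(C(=O)OC)[C@H]1CC2=C(C)[C@H](O)CC[C@]2(C)C[C@H]1OC(C)=O | intermediate
32 | angelic acid, (Z)-2-methylbut-2-enoic acid | C/C=C(/C)C(=O)O | starting material
33 | angelic 2,4,6-trichlorobenzoic anhydride | C/C=C(/C)C(=O)OC(=O)c1c(Cl)cc(Cl)cc1Cl | intermediate
34 | methyl 8β-acetoxy-3α-(angeloyloxy)eudesma-4,11(13)-dien-12-oate | C=C(C(=O)OC)[C@H]1CC2=C(C)[C@H](OC(=O)/C(C)=C\C)CC[C@]2(C)C[C@H]1OC(C)=O | intermediate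
35 | methyl (3R,5S,7R,8R,10R)-8-acetoxy-3-(angeloyloxy)-5-hydroperoxyeudesma-4(15),11(13)-dien-12-oate (CNP0116769.2) | C=C(C(=O)OC)[C@H]1C[C@@]2(OO)C(=C)[C@H](OC(=O)/C(C)=C\C)CC[C@]2(C)C[C@H]1OC(C)=O | target

**Step count and risks**
Total step count: 20. Longest linear sequence: 20 steps (1 → 35).

Step 8 (proposed new method). What may go wrong: the cascade may stop after ring A by proton loss from the C10 cation; the 5-endo (cyclopropyl gold carbene) manifold may compete with 6-endo closure; the enol ether may be protodesilylated before it can act as terminator; or the ligand may discriminate poorly between the two alkene faces. The fallback uses known chemistry, a Robinson annulation on a chiral imine. None of the chain compounds 1–14 can be carried over, so it sets out from no numbered compound but from commercial racemic 7-methyl-1,4-dioxaspiro[4.5]decan-8-one F1, and it comes back to the route at 15. F1 is condensed with (R)-1-phenylethylamine (toluene, reflux, water removal) to the imine F2. Its more substituted enamine tautomer adds to ethyl vinyl ketone (THF, 40 °C) in the known deracemising Michael addition, and aqueous acetic acid then releases (R)-7-methyl-7-(3-oxopentyl)-1,4-dioxaspiro[4.5]decan-8-one F3 with the quaternary C10 in place; the (R)-amine is chosen by analogy with the parent 2-methylcyclohexanone case. NaOMe in MeOH closes ring A by aldol condensation to 8,8-(ethylenedioxy)-11,12,13-trinoreudesm-4-en-3-one F4. Li in NH3/THF at −78 °C reduces the enone to the trans-fused C3 enolate, which is trapped with PhNTf2 as 8,8-(ethylenedioxy)-11,12,13-trinoreudesm-3-en-3-yl trifluoromethanesulfonate F5. Pd(OAc)2, PPh3, n-Bu3N and HCO2H in DMF at 60 °C replace the triflate by hydrogen to give 8,8-(ethylenedioxy)-11,12,13-trinoreudesm-3-ene F6, and 1 M HCl in THF then gives 15.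

Step 20. What may go wrong: singlet oxygen may attack the β face, or hydrogen abstraction may take place at C6, so that 5β-hydroperoxides and 4-hydroperoxy-5-enes form beside the wanted isomer; the α-oriented 3-ester may also slow attack on the α face. The fallback changes what controls the face and moves the ene reaction ahead of the esterification; it sets out from 31 and comes back at 35. Photo-oxygenation of the free allylic alcohol 31 (O2, tetraphenylporphyrin, light, CDCl3 or CCl4) uses the known hydroxy-directing effect, in which hydrogen bonding steers singlet oxygen to the face of the hydroxyl (α), and should give methyl 8β-acetoxy-5α-hydroperoxy-3α-hydroxyeudesma-4(15),11(13)-dien-12-oate F7. The hydroperoxide, being more acidic and more nucleophilic than the hindered C3 alcohol, is then masked with 2-methoxypropene and pyridinium p-toluenesulfonate (CH2Cl2, −20 °C) as the 2-methoxyprop-2-yl peroxyketal F8. The 3α-hydroxyl is esterified with mixed anhydride 33 (toluene, 60 °C) to the peroxyketal angelate F9, and AcOH/THF/H2O at 23 °C frees the hydroperoxide to give 35.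

Step 18. What may go wrong: the substrate's own preference for axial (α-face) hydride delivery may override the catalyst, so that the 3β-alcohol forms, or the borane may reduce the acrylate. The fallback accepts the substrate preference and corrects C3 in the esterification; it sets out from 30 and comes back at 34, passing 31 by. Luche reduction of 30 (NaBH4, CeCl3·7H2O, MeOH, −78 °C) should give methyl 8β-acetoxy-3β-hydroxyeudesma-4,11(13)-dien-12-oate F10 without touching the acrylate. Mitsunobu esterification of F10 with angelic acid 32 (PPh3, diisopropyl azodicarboxylate, toluene, 0 °C) then installs the angelate with inversion at C3 and gives 34.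

**Further compounds**
F1 | step 8 | (±)-7-methyl-1,4-dioxaspiro[4.5]decan-8-one | CC1CC2(CCC1=O)OCCO2
F2 | step 8 | imine of F1 with (R)-1-phenylethylamine | CC1CC2(CCC1=N[C@H](C)c1ccccc1)OCCO2
F3 | step 8 | (R)-7-methyl-7-(3-oxopentyl)-1,4-dioxaspiro[4.5]decan-8-one | CCC(=O)CC[C@]1(C)CC2(CCC1=O)OCCO2
F4 | step 8 | 8,8-(ethylenedioxy)-11,12,13-trinoreudesm-4-en-3-one (10β-methyl) | O=C1CC[C@]2(C)CC3(CCC2=C1C)OCCO3
F5 | step 8 | 8,8-(ethylenedioxy)-11,12,13-trinoreudesm-3-en-3-yl trifluoromethanesulfonate (5α-H) | FC(F)(F)S(=O)(=O)OC1=C(C)[C@@H]2CCC3(OCCO3)C[C@@]2(C)CC1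
F6 | step 8 | 8,8-(ethylenedioxy)-11,12,13-trinoreudesm-3-ene (5α-H) | C1=C(C)[C@@H]2CCC3(OCCO3)C[C@@]2(C)CC1
F7 | step 20 | methyl 8β-acetoxy-5α-hydroperoxy-3α-hydroxyeudesma-4(15),11(13)-dien-12-oate | C=C(C(=O)OC)[C@H]1C[C@@]2(OO)C(=C)[C@H](O)CC[C@]2(C)C[C@H]1OC(C)=O
F8 | step 20 | methyl 8β-acetoxy-3α-hydroxy-5α-[(2-methoxypropan-2-yl)peroxy]eudesma-4(15),11(13)-dien-12-oate | C=C(C(=O)OC)[C@H]1C[C@@]2(OOC(C)(C)OC)C(=C)[C@H](O)CC[C@]2(C)C[C@H]1OC(C)=O
F9 | step 20 | methyl 8β-acetoxy-3α-(angeloyloxy)-5α-[(2-methoxypropan-2-yl)peroxy]eudesma-4(15),11(13)-dien-12-oate | C=C(C(=O)OC)[C@H]1C[C@@]2(OOC(C)(C)OC)C(=C)[C@H](OC(=O)/C(C)=C\C)CC[C@]2(C)C[C@H]1OC(C)=O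
F10 | step 18 | methyl 8β-acetoxy-3β-hydroxyeudesma-4,11(13)-dien-12-oate | C=C(C(=O)OC)[C@H]1CC2=C(C)[C@@H](O)CC[C@]2(C)C[C@H]1OC(C)=O
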